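**Retrosynthetic overview**
1. The target has four aromatic rings (benzene and pyrrole rings of the indole, the oxazole, the pyrrole). All are bought intact, so no ring is formed in the route.
2. Key disconnection: the indole C3–oxazole C5 bond, made in one pot by halogen dance, zincation and Negishi coupling of a 5-iodo-2-(N-SEM-pyrrol-2-yl)oxazole with an N-Boc-6-bromo-3-iodo-4-methoxyindole.
3. Enabling feature: on the oxazole ring the iodine (C4) and the indolyl carbon (C5) are neighbours, C2 is blocked by the pyrrole ring, and C4–H is the only oxazole hydrogen. A 5-iodooxazole therefore rearranges under amide base to the 4-iodo-5-metallo isomer (carbanion at C5 beside O1), and the iodine that activates the fragment ends exactly where the target needs it.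
4. Second disconnection: the oxazole C2–pyrrole C2 bond, by Negishi coupling of an N-SEM-pyrrol-2-ylzinc chloride with 2-bromooxazole. The indole partner comes from 6-bromo-4-methoxyindole by C3 iodination and N-Boc protection.
5. End game: methanolysis of the Boc group, then fluoride cleavage of the SEM group.

Key step: step 6

Assumption: 6-bromo-4-methoxy-1H-indole, 2-bromo-1,3-oxazole and 2-(tributylstannyl)-1,3-oxazole are taken as catalogue building blocks.
Abbreviations: SEM = [2-(trimethylsilyl)ethoxy]methyl; Boc = tert-butoxycarbonyl.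

**Route**

Step 1
Reactants: 1 6-bromo-4-methoxy-1H-indole
Product: 2 6-bromo-3-iodo-4-methoxy-1H-indole
Conditions: I2 (1.05 equiv), KOH (2.5 equiv), DMF, 0 °C to rt, dark
Reagents that add atoms: iodine, II
Why: Electrophilic aromatic iodination of the indolyl anion should go to C3, the most nucleophilic carbon of the indole, and leaves the bromide and the methoxy group untouched.

Step 2
Reactants: 2 6-bromo-3-iodo-4-methoxy-1H-indole
Product: 3 tert-butyl 6-bromo-3-iodo-4-methoxy-1H-indole-1-carboxylate
Conditions: Boc2O (1.2 equiv), DMAP (0.1 equiv), CH2Cl2, rt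
Reagents that add atoms: di-tert-butyl dicarbonate, CC(C)(C)OC(=O)OC(=O)OC(C)(C)C
Why: DMAP-catalysed N-acylation (carbamate formation) of the indole nitrogen should stabilise the light-sensitive 3-iodoindole and make its C3–I bond electron-poor for the later oxidative addition.

Step 3
Reactants: 4 1H-pyrrole
Product: 6 1-{[2-(trimethylsilyl)ethoxy]methyl}-1H-pyrrole (1-SEM-pyrrole), via sodium pyrrolide 5 (not isolated)
Conditions: NaH (1.2 equiv), DMF, 0 °C; then SEMCl (1.1 equiv), 0 °C to rt
Reagents that add atoms: 2-(trimethylsilyl)ethoxymethyl chloride (SEMCl), C[Si](C)(C)CCOCCl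
Why: SN2 N-alkylation of sodium pyrrolide by the chloromethyl ether should give the N-SEM pyrrole, whose protecting group survives alkyllithium and amide bases and assists α-lithiation.

Step 4
Reactants: 6 1-SEM-pyrrole; 7 2-bromo-1,3-oxazole
Product: 10 2-(1-SEM-1H-pyrrol-2-yl)-1,3-oxazole, via 2-lithio-1-SEM-pyrrole 8 (not isolated), via 1-SEM-pyrrol-2-ylzinc chloride 9 (not isolated)
Conditions: n-BuLi (1.05 equiv), DME, −10 °C; ZnCl2 (1.1 equiv), THF, −10 °C to rt; then 7 (0.9 equiv), Pd(PPh3)4 (3 mol %), THF, 50 °C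
Reagents that add atoms: none
Why: SEM-assisted α-lithiation of the pyrrole, transmetalation to zinc and Negishi cross-coupling at the activated C2–Br bond of 7 under Pd(PPh3)4 (zerovalent palladium) should join pyrrole C2 to oxazole C2, the mild zinc reagent leaving the oxazole C–H bonds and the SEM group untouched.

Step 5
Reactants: 10 2-(1-SEM-1H-pyrrol-2-yl)-1,3-oxazole
Product: 12 5-iodo-2-(1-SEM-1H-pyrrol-2-yl)-1,3-oxazole, via 5-lithiooxazole 11 (not isolated)
Conditions: LiN(iPr)2 (LDA, 1.1 equiv), THF, −78 °C; then cannulation into I2 (1.5 equiv), THF, −78 °C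
Reagents that add atoms: iodine, II
Why: Directed deprotonation and iodine quench: with C2 blocked by the pyrrole, LiN(iPr)2 removes the most acidic remaining oxazole hydrogen at C5 (beside O1), and inverse addition of 11 into excess I2 should trap it before lithiated and iodinated oxazole can coexist and start an iodine migration.

Step 6
Reactants: 12 5-iodo-2-(1-SEM-1H-pyrrol-2-yl)-1,3-oxazole; 3 tert-butyl 6-bromo-3-iodo-4-methoxy-1H-indole-1-carboxylate
Product: 16 tert-butyl 6-bromo-3-[4-iodo-2-(1-SEM-1H-pyrrol-2-yl)-1,3-oxazol-5-yl]-4-methoxy-1H-indole-1-carboxylate, via 5-iodo-4-lithiooxazole 13 (not isolated), via 4-iodo-5-lithiooxazole 14 (not isolated), via 4-iodooxazol-5-ylzinc chloride 15 (not isolated)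
Conditions: LiN(iPr)2 (1.3 equiv), THF, −78 °C; ZnCl2 (1.5 equiv), −78 to 0 °C; then 3 (0.8 equiv), Pd(PPh3)4 (5 mol %), THF, 25 to 45 °C
Reagents that add atoms: none
Why: LiN(iPr)2 removes the only hydrogen left on the oxazole (C4–H, acidified by the neighbouring C5–I bond) to give 13, and a relay of intermolecular iodine–lithium exchanges (halogen dance) moves the iodine from C5 to C4 until the thermodynamic anion 14 is reached, whose carbanion lies at C5 beside O1; ZnCl2 then fixes it as the non-basic zinc reagent 15. Pd(PPh3)4 (zerovalent palladium) inserts into the C3–I bond of 3, and transmetalation with 15 and reductive elimination form the indole C3–oxazole C5 bond, so that two carbons that are both nucleophilic in the parent heteroarenes are joined by reversing the polarity of indole C3 (Negishi cross-coupling). The closest known reaction type is the halogen dance of 5-halooxazoles that carry a C2 substituent, followed by Negishi coupling of the 4-halooxazol-5-ylzinc halide with an aryl iodide. No ring is closed and no stereocentre is formed, so neither a mode of closure nor a controlling element has to be named. The step needs site selectivity among three carbon–halogen bonds: oxidative addition should go to the C3–I bond of 3, made electron-poor by the N-Boc group, in preference to the C6–Br bond (bromide against iodide) and to the oxazole C4–I bond, which sits at the least reactive position of the oxazole and is flanked by the electron-rich C–Zn carbon in 15 and by the bulky 4-methoxyindol-3-yl group in 16. It also needs the amide base to be spent before 3 is added, which the order of addition secures, so that neither the Boc group nor the indole C5–H between the methoxy group and bromine meets LiN(iPr)2, and the pyrrole at oxazole C2 rules out ring opening of the metalated oxazole to an isocyanide.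

Step 7
Reactants: 16 tert-butyl 6-bromo-3-[4-iodo-2-(1-SEM-1H-pyrrol-2-yl)-1,3-oxazol-5-yl]-4-methoxy-1H-indole-1-carboxylate
Product: 17 6-bromo-3-[4-iodo-2-(1-SEM-1H-pyrrol-2-yl)-1,3-oxazol-5-yl]-4-methoxy-1H-indole
Conditions: NaOMe (0.3 equiv), MeOH/THF 1:1, rt
Reagents that add atoms: none
Why: Base-catalysed methanolysis (transesterification) of the N-acylindole carbamate, with the indolide as leaving group, should remove the Boc group without touching the SEM group, the C–I bond or the C–Br bond.

Step 8
Reactants: 17 6-bromo-3-[4-iodo-2-(1-SEM-1H-pyrrol-2-yl)-1,3-oxazol-5-yl]-4-methoxy-1H-indole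
Product: 18 6-bromo-3-[4-iodo-2-(1H-pyrrol-2-yl)-1,3-oxazol-5-yl]-4-methoxy-1H-indole
Conditions: Bu4NF (5 equiv, 1 M in THF), THF, 65 °C; aqueous work-up
Reagents that add atoms: none
Why: Fluoride-induced fragmentation of the SEM group (attack at silicon, loss of ethene and formaldehyde) should free the pyrrole N–H under conditions that leave the aryl iodide and the aryl bromide intact.

**Compound list**
1 | 6-bromo-4-methoxy-1H-indole | COc1cc(Br)cc2[nH]ccc12 | starting material
2 | 6-bromo-3-iodo-4-methoxy-1H-indole | COc1cc(Br)cc2[nH]cc(I)c12 | intermediate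
3 | tert-butyl 6-bromo-3-iodo-4-methoxy-1H-indole-1-carboxylate | COc1cc(Br)cc2n(C(=O)OC(C)(C)C)cc(I)c12 | intermediate
4 | 1H-pyrrole | c1cc[nH]c1 | starting material
5 | sodium pyrrol-1-ide | [Na+].c1cc[n-]c1 | intermediate
6 | 1-{[2-(trimethylsilyl)ethoxy]methyl}-1H-pyrrole | C[Si](C)(C)CCOCn1cccc1 | intermediate
7 | 2-bromo-1,3-oxazole | Brc1ncco1 | starting material
8 | 2-lithio-1-{[2-(trimethylsilyl)ethoxy]methyl}-1H-pyrrole | [Li]c1cccn1COCC[Si](C)(C)C | intermediate
9 | chloro(1-{[2-(trimethylsilyl)ethoxy]methyl}-1H-pyrrol-2-yl)zinc | Cl[Zn]c1cccn1COCC[Si](C)(C)C | intermediate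
10 | 2-(1-{[2-(trimethylsilyl)ethoxy]methyl}-1H-pyrrol-2-yl)-1,3-oxazole | C[Si](C)(C)CCOCn1cccc1-c1ncco1 | intermediate
11 | 5-lithio-2-(1-{[2-(trimethylsilyl)ethoxy]methyl}-1H-pyrrol-2-yl)-1,3-oxazole | [Li]c1cnc(-c2cccn2COCC[Si](C)(C)C)o1 | intermediate
12 | 5-iodo-2-(1-{[2-(trimethylsilyl)ethoxy]methyl}-1H-pyrrol-2-yl)-1,3-oxazole | Ic1cnc(-c2cccn2COCC[Si](C)(C)C)o1 | intermediate
13 | 5-iodo-4-lithio-2-(1-{[2-(trimethylsilyl)ethoxy]methyl}-1H-pyrrol-2-yl)-1,3-oxazole | [Li]c1nc(-c2cccn2COCC[Si](C)(C)C)oc1I | intermediate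
14 | 4-iodo-5-lithio-2-(1-{[2-(trimethylsilyl)ethoxy]methyl}-1H-pyrrol-2-yl)-1,3-oxazole | [Li]c1oc(-c2cccn2COCC[Si](C)(C)C)nc1I | intermediate
15 | chloro[4-iodo-2-(1-{[2-(trimethylsilyl)ethoxy]methyl}-1H-pyrrol-2-yl)-1,3-oxazol-5-yl]zinc | Cl[Zn]c1oc(-c2cccn2COCC[Si](C)(C)C)nc1I | intermediate
16 | tert-butyl 6-bromo-3-[4-iodo-2-(1-{[2-(trimethylsilyl)ethoxy]methyl}-1H-pyrrol-2-yl)-1,3-oxazol-5-yl]-4-methoxy-1H-indole-1-carboxylate | COc1cc(Br)cc2n(C(=O)OC(C)(C)C)cc(-c3oc(-c4cccn4COCC[Si](C)(C)C)nc3I)c12 | intermediate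
17 | 6-bromo-3-[4-iodo-2-(1-{[2-(trimethylsilyl)ethoxy]methyl}-1H-pyrrol-2-yl)-1,3-oxazol-5-yl]-4-methoxy-1H-indole | COc1cc(Br)cc2[nH]cc(-c3oc(-c4cccn4COCC[Si](C)(C)C)nc3I)c12 | intermediate
18 | 6-bromo-3-[4-iodo-2-(1H-pyrrol-2-yl)-1,3-oxazol-5-yl]-4-methoxy-1H-indole | COc1cc(Br)cc2[nH]cc(-c3oc(-c4ccc[nH]4)nc3I)c12 | target

**Step count**
Total steps: 8. Longest linear sequence: 6 steps (steps 3, 4, 5, 6, 7, 8, from pyrrole 4).

**Steps most likely to fail**

Step 6. The iodine migration may stop short or disproportionate (loss of iodine from part of the material, double iodination of another part). Palladium may also insert into the oxazole C4–I bond of the zinc reagent or of the product, which would lead to oligomerisation, and coupling at the hindered indole C3 beside the methoxy group may be slow.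
Fallback, setting out from 2 and 10 and coming back at 18: the iodine is put on after the coupling instead of being carried through it.
- Compound 2 is deprotonated with NaH in THF at 0 °C to sodium 6-bromo-3-iodo-4-methoxyindol-1-ide F1 and silylated with iPr3SiCl to 6-bromo-3-iodo-4-methoxy-1-[tri(propan-2-yl)silyl]-1H-indole F2, whose bulky silyl group shields indole C2–H from later metalation.
- Compound 10 is lithiated at C5 as in step 5 (giving 11) and transmetalated with ZnCl2 to chloro[2-(1-SEM-1H-pyrrol-2-yl)-1,3-oxazol-5-yl]zinc F3, which carries no carbon–iodine bond.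
- Negishi coupling of F3 with F2 (Pd(PPh3)4, THF, 50 °C) should give 6-bromo-4-methoxy-3-[2-(1-SEM-1H-pyrrol-2-yl)-1,3-oxazol-5-yl]-1-[tri(propan-2-yl)silyl]-1H-indole F4.
- Magnesiation of the last oxazole C–H with (2,2,6,6-tetramethylpiperidin-1-yl)MgCl·LiCl in THF at 0 °C should give the C4-chloromagnesio derivative of F4 F5.
- Quenching with I2 gives 6-bromo-3-[4-iodo-2-(1-SEM-1H-pyrrol-2-yl)-1,3-oxazol-5-yl]-4-methoxy-1-[tri(propan-2-yl)silyl]-1H-indole F6.
- Bu4NF in THF (rt, then 65 °C) removes both the silyl group and the SEM group and gives 18.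

Step 5. Iodine migration may start during the quench if lithiated and iodinated oxazole coexist, which would scramble the iodine between C4 and C5, and metalation may compete at pyrrole C5.
Fallback, setting out from 10 and coming back at 12: the C5–I bond is formed with no base present. Lithio compound 11 is quenched with Bu3SnCl to 5-(tributylstannyl)-2-(1-SEM-1H-pyrrol-2-yl)-1,3-oxazole F7, which is isolated. Iododestannylation with I2 (1.0 equiv) in CH2Cl2 at 0 °C should then give 12.

Step 4. Lithiation of the SEM-pyrrole may be incomplete or go to the wrong site, and the labile 2-bromooxazole may decompose or homocouple under the coupling conditions.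
Fallback, setting out from 6 and coming back at 10: the roles of the two partners are exchanged. Bromination of 6 with N-bromosuccinimide in THF at −78 °C should give 2-bromo-1-{[2-(trimethylsilyl)ethoxy]methyl}-1H-pyrrole F8. Stille coupling of F8 with purchased 2-(tributylstannyl)-1,3-oxazole (Pd(PPh3)4, toluene, 100 °C) should give 10.

Further compounds
F1 | step 6 | sodium 6-bromo-3-iodo-4-methoxyindol-1-ide | COc1cc(Br)cc2[n-]cc(I)c12.[Na+]
F2 | step 6 | 6-bromo-3-iodo-4-methoxy-1-[tri(propan-2-yl)silyl]-1H-indole | COc1cc(Br)cc2n([Si](C(C)C)(C(C)C)C(C)C)cc(I)c12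
F3 | step 6 | chloro[2-(1-{[2-(trimethylsilyl)ethoxy]methyl}-1H-pyrrol-2-yl)-1,3-oxazol-5-yl]zinc | Cl[Zn]c1cnc(-c2cccn2COCC[Si](C)(C)C)o1
F4 | step 6 | 6-bromo-4-methoxy-3-[2-(1-{[2-(trimethylsilyl)ethoxy]methyl}-1H-pyrrol-2-yl)-1,3-oxazol-5-yl]-1-[tri(propan-2-yl)silyl]-1H-indole | COc1cc(Br)cc2n([Si](C(C)C)(C(C)C)C(C)C)cc(-c3cnc(-c4cccn4COCC[Si](C)(C)C)o3)c12
F5 | step 6 | chloro{5-[6-bromo-4-methoxy-1-(tri(propan-2-yl)silyl)-1H-indol-3-yl]-2-(1-{[2-(trimethylsilyl)ethoxy]methyl}-1H-pyrrol-2-yl)-1,3-oxazol-4-yl}magnesium | COc1cc(Br)cc2n([Si](C(C)C)(C(C)C)C(C)C)cc(-c3oc(-c4cccn4COCC[Si](C)(C)C)nc3[Mg]Cl)c12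
F6 | step 6 | 6-bromo-3-[4-iodo-2-(1-{[2-(trimethylsilyl)ethoxy]methyl}-1H-pyrrol-2-yl)-1,3-oxazol-5-yl]-4-methoxy-1-[tri(propan-2-yl)silyl]-1H-indole | COc1cc(Br)cc2n([Si](C(C)C)(C(C)C)C(C)C)cc(-c3oc(-c4cccn4COCC[Si](C)(C)C)nc3I)c12
F7 | step 5 | 5-(tributylstannyl)-2-(1-{[2-(trimethylsilyl)ethoxy]methyl}-1H-pyrrol-2-yl)-1,3-oxazole | CCCC[Sn](CCCC)(CCCC)c1cnc(-c2cccn2COCC[Si](C)(C)C)o1
F8 | step 4 | 2-bromo-1-{[2-(trimethylsilyl)ethoxy]methyl}-1H-pyrrole | Brc1cccn1COCC[Si](C)(C)C
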